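**Plan**

- Ring numbering used throughout: O1, C2 (carries the carbinol carbon C1'), C3 (4-methoxyphenyl), C4 (OH), C5 (CH2). The target is 2S,3R,4S,1'R, with all three ring substituents cis.
- Retrosynthesis: C4–OH is traced back to C4–Si and C1'–OH to the aryl ketone. The oxolane is then cut at C2–C3 and O1–C5 into a Z-cinnamylsilane and an arylglyoxal, and the silane is cut at the alkyne–CH2Si bond.
- Enabling feature: a cis C3-aryl/C4-oxygen pair next to an unsubstituted C5 is the pattern left when carbon and silicon add anti across a Z-alkene and the aldehyde oxygen closes on the former CH2Si carbon.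
- Forward: the silane (three steps) and the glyoxal (one step) are made separately and joined in one annulation that forms the only ring. Ketone reduction and C–Si oxidation finish the route.
- Stereochemistry: C3/C4 come from the Z geometry and anti SE2' addition. C2 is set relative to C3 by an open antiperiplanar transition state and in absolute terms by a chiral Sc(OTf)3–pybox complex. C1' comes from chelation-controlled hydride delivery and C4–O from Fleming–Tamao oxidation with retention.

Key step: step 5

Assumption: the ligand 2,6-bis(4-phenyl-4,5-dihydrooxazol-2-yl)pyridine (Ph-pybox) is used as the enantiomer that leaves the Si face of the scandium-bound aldehyde open; the sense of induction is to be established in the first experiment.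

**Step 1**
Reactants: 1 (chloromethyl)dimethylphenylsilane
Product: 2 (iodomethyl)dimethylphenylsilane
Conditions: NaI, acetone, reflux
Reagents that add atoms: sodium iodide, [Na+].[I-]
Why: Finkelstein halide exchange driven by precipitation of NaCl, carried out because the chloride alkylates acetylides too slowly.

**Step 2**
Reactants: 3 1-ethynyl-4-methoxybenzene; 2 (iodomethyl)dimethylphenylsilane
Product: 5 dimethyl[3-(4-methoxyphenyl)prop-2-yn-1-yl]phenylsilane, via lithium (4-methoxyphenyl)acetylide 4 (not isolated)
Conditions: n-BuLi (1.0 equiv), THF, −78 → 0 °C; then 2, reflux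
Reagents that add atoms: none
Why: SN2 alkylation of a lithium acetylide by a primary α-silyl iodide is the standard entry to propargylsilanes, and one equivalent of base should avoid propargyl-to-allenyl isomerisation.

**Step 3**
Reactants: 5 dimethyl[3-(4-methoxyphenyl)prop-2-yn-1-yl]phenylsilane
Product: 6 (Z)-dimethyl[3-(4-methoxyphenyl)prop-2-en-1-yl]phenylsilane
Conditions: H2 (1 atm), Pd/CaCO3 poisoned with Pb(OAc)2, quinoline, EtOAc, rt
Reagents that add atoms: none
Why: Lindlar semi-hydrogenation delivers both hydrogens to one face of the alkyne on the poisoned palladium surface, so the Z-alkene should form and the allylic C–Si bond should stay intact.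

**Step 4**
Reactants: 7 1-(3,4-dimethoxyphenyl)ethan-1-one
Product: 9 2-(3,4-dimethoxyphenyl)-2-oxoacetaldehyde, via arylglyoxal hydrate 8 (not isolated)
Conditions: SeO2, 1,4-dioxane–H2O, reflux; filter; then PhMe, Dean–Stark, Kugelrohr distillation, use at once
Reagents that add atoms: selenium dioxide, O=[Se]=O
Why: Riley oxidation converts the methyl group of an aryl methyl ketone into the aldehyde, which forms first as its hydrate and is dehydrated because the annulation needs the free, chelating 1,2-dicarbonyl unit.

**Step 5**
Reactants: 6 (Z)-dimethyl[3-(4-methoxyphenyl)prop-2-en-1-yl]phenylsilane; 9 2-(3,4-dimethoxyphenyl)-2-oxoacetaldehyde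
Product: 11 (3,4-dimethoxyphenyl)[(2S,3S,4S)-4-[dimethyl(phenyl)silyl]-3-(4-methoxyphenyl)oxolan-2-yl]methanone, via β-silyl cation alkoxide 10 (not isolated)
Conditions: Sc(OTf)3 (10 mol %), Ph-pybox (12 mol %, enantiomer giving the 2S,3S,4S ketone), NaB[3,5-(CF3)2C6H3]4 (10 mol %), 4 Å MS, CH2Cl2, −20 °C; cold pH 7 buffer quench
Reagents that add atoms: none
Why: Proposed new method: the 1,2-dicarbonyl unit of 9 binds the Sc(OTf)3–pybox complex through both oxygens, the aryl-bearing alkene carbon of 6 attacks the aldehyde carbon anti to the C–Si bond (SE2') to give the silicon-bridged cation 10, and the scandium alkoxide opens the bridge at CH2 so that silicon ends on C4 and the catalyst is released; the closest known reaction type is the Lewis-acid [3+2] annulation of allylsilanes with aldehydes and chelating 1,2-dicarbonyl compounds, known with stoichiometric SnCl4 or BF3·OEt2 and, for other dicarbonyl partners, with chiral scandium–pybox catalysts, but not for a γ-aryl Z-allylsilane with an arylglyoxal. The oxolane closes by attack of oxygen on the primary carbon of the three-membered siliranium bridge with inversion, formally a 5-endo closure on the C4–C5 bridge, in preference to the 4-exo closure at C4 that would give an oxetane. C3 and C4 are set relative to each other by anti addition of carbon and silicon across the Z double bond, which places aryl and silyl cis. C2 is set relative to C3 by an open antiperiplanar transition state in which the anisyl group and the CH2Si arm of the Z-silane both sit on the side of the aldehyde hydrogen, away from the chelate, which places the aroyl group cis to the aryl group; its absolute configuration comes from the ligand, which leaves the Si face of the bound aldehyde open. The step needs attack at the γ carbon, ring closure faster than loss of silicon or of a proton from 10, and no epimerisation at C2; the β-silicon effect, the more cationic scandium centre made by the borate salt, the low temperature and the buffered quench are meant to secure these.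

**Step 6**
Reactants: 11 (3,4-dimethoxyphenyl)[(2S,3S,4S)-4-[dimethyl(phenyl)silyl]-3-(4-methoxyphenyl)oxolan-2-yl]methanone
Product: 12 (R)-(3,4-dimethoxyphenyl)[(2S,3S,4S)-4-[dimethyl(phenyl)silyl]-3-(4-methoxyphenyl)oxolan-2-yl]methanol
Conditions: Zn(BH4)2, Et2O–CH2Cl2, −30 → 0 °C; then H2O
Reagents that add atoms: none
Why: In this chelation-controlled reduction zinc bridges the ketone oxygen and O1, and hydride should enter on the side of C2–H, away from C3 and its cis aryl group, which gives the 1'R alcohol.

**Step 7**
Reactants: 12 (R)-(3,4-dimethoxyphenyl)[(2S,3S,4S)-4-[dimethyl(phenyl)silyl]-3-(4-methoxyphenyl)oxolan-2-yl]methanol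
Product: 14 (3S,4R,5S)-5-[(R)-(3,4-dimethoxyphenyl)(hydroxy)methyl]-4-(4-methoxyphenyl)oxolan-3-ol, via silyl tert-butyl peroxide 13 (not isolated)
Conditions: KH, tBuOOH (anhydrous), NMP, 0 °C → rt; then Bu4NF, 70 °C
Reagents that add atoms: tert-butyl hydroperoxide, CC(C)(C)OO
Why: In this Fleming–Tamao oxidation under basic conditions the peroxide anion displaces phenyl from silicon, fluoride then triggers the shift of C4 from silicon to oxygen with retention and cleaves the silyl ether, and the basic medium spares the electron-rich arenes and the benzylic alcohol that electrophilic dearylation would attack.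

**Compound list**

1 | (chloromethyl)dimethylphenylsilane | ClC[Si](C)(C)c1ccccc1 | starting material
2 | (iodomethyl)dimethylphenylsilane | IC[Si](C)(C)c1ccccc1 | intermediate
3 | 1-ethynyl-4-methoxybenzene | COc1ccc(C#C)cc1 | starting material
4 | lithium (4-methoxyphenyl)acetylide | [Li]C#Cc1ccc(OC)cc1 | intermediate (not isolated)
5 | dimethyl[3-(4-methoxyphenyl)prop-2-yn-1-yl]phenylsilane | COc1ccc(cc1)C#CC[Si](C)(C)c1ccccc1 | intermediate
6 | (Z)-dimethyl[3-(4-methoxyphenyl)prop-2-en-1-yl]phenylsilane | COc1ccc(cc1)/C=C\C[Si](C)(C)c1ccccc1 | intermediate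
7 | 1-(3,4-dimethoxyphenyl)ethan-1-one | CC(=O)c1ccc(OC)c(OC)c1 | starting material
8 | 1-(3,4-dimethoxyphenyl)-2,2-dihydroxyethan-1-one (arylglyoxal hydrate) | COc1ccc(cc1OC)C(=O)C(O)O | intermediate (not isolated)
9 | 2-(3,4-dimethoxyphenyl)-2-oxoacetaldehyde | COc1ccc(cc1OC)C(=O)C=O | intermediate
10 | β-silyl cation alkoxide: open-chain adduct with C2 and C3 configured as in 11, cation at the former central alkene carbon, drawn in its open form without the scandium ion | COc1ccc([C@H]([CH+]C[Si](C)(C)c2ccccc2)[C@@H](C(=O)c3ccc(OC)c(OC)c3)[O-])cc1 | intermediate (not isolated)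
11 | (3,4-dimethoxyphenyl)[(2S,3S,4S)-4-[dimethyl(phenyl)silyl]-3-(4-methoxyphenyl)oxolan-2-yl]methanone (all-cis) | COc1ccc([C@H]2[C@@H](C(=O)c3ccc(OC)c(OC)c3)OC[C@H]2[Si](C)(C)c2ccccc2)cc1 | intermediate
12 | (R)-(3,4-dimethoxyphenyl)[(2S,3S,4S)-4-[dimethyl(phenyl)silyl]-3-(4-methoxyphenyl)oxolan-2-yl]methanol | COc1ccc([C@H]2[C@@H]([C@H](O)c3ccc(OC)c(OC)c3)OC[C@H]2[Si](C)(C)c2ccccc2)cc1 | intermediate
13 | (R)-[(2S,3S,4S)-4-[(tert-butylperoxy)dimethylsilyl]-3-(4-methoxyphenyl)oxolan-2-yl](3,4-dimethoxyphenyl)methanol | COc1ccc([C@H]2[C@@H]([C@H](O)c3ccc(OC)c(OC)c3)OC[C@H]2[Si](C)(C)OOC(C)(C)C)cc1 | intermediate (not isolated)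
14 | (3S,4R,5S)-5-[(R)-(3,4-dimethoxyphenyl)(hydroxy)methyl]-4-(4-methoxyphenyl)oxolan-3-ol | COc1ccc([C@H]2[C@@H]([C@H](O)c3ccc(OC)c(OC)c3)OC[C@H]2O)cc1 | target

**Step count**

Total: 7 steps. Longest linear sequence: 6 steps (1, 2, 3, 5, 6, 7).

**Steps most likely to fail**

Step 5 (Proposed new method). The bound aldehyde may be attacked on both faces. The cation 10 may lose silicon (simple allylation) or a proton (ene-type outcome) before the alkoxide closes on C5. The silane may add with the opposite C2/C3 topicity, or C2 may epimerise on the Lewis acid. The fallback uses known chemistry and sets out from 6 and 9. The annulation is run in its established stoichiometric form with the chelating Lewis acid SnCl4 (1.1 equiv, CH2Cl2, −78 °C), which should give the all-cis ketone as the racemate, that is 11 together with its mirror image (3,4-dimethoxyphenyl)[(2R,3R,4R)-4-[dimethyl(phenyl)silyl]-3-(4-methoxyphenyl)oxolan-2-yl]methanone F1. Preparative chromatography on a chiral stationary phase (amylose tris(3,5-dimethylphenylcarbamate), hexane–iPrOH) would then deliver 11, where the route is rejoined before step 6. This fallback does not correct a wrong C2/C3 topicity.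

Step 7. The aryl–silicon bond at the hindered all-cis C4 may resist attack by the peroxide anion, or the C4–Si bond may be cleaved by protonation during the hot fluoride stage. The fallback changes the silicon mask to one whose carbon ligand leaves with fluoride at room temperature; it sets out from 3 and 9 and returns at 14. Diphenylmethane with n-BuLi (THF, 0 °C) would give diphenylmethyllithium F2. With chloro(chloromethyl)dimethylsilane at −78 °C this should give benzhydryl(chloromethyl)dimethylsilane F3, and NaI in acetone would convert it into benzhydryl(iodomethyl)dimethylsilane F4. Alkylation of acetylide 4, made from 3 as in step 2, would give benzhydryl[3-(4-methoxyphenyl)prop-2-yn-1-yl]dimethylsilane F5. Semi-hydrogenation as in step 3 would give (Z)-benzhydryl[3-(4-methoxyphenyl)prop-2-en-1-yl]dimethylsilane F6. Annulation with 9 as in step 5 would give [(2S,3S,4S)-4-[benzhydryl(dimethyl)silyl]-3-(4-methoxyphenyl)oxolan-2-yl](3,4-dimethoxyphenyl)methanone F7, where the bulkier silicon should also disfavour simple allylation. Zn(BH4)2 as in step 6 would give (R)-[(2S,3S,4S)-4-[benzhydryl(dimethyl)silyl]-3-(4-methoxyphenyl)oxolan-2-yl](3,4-dimethoxyphenyl)methanol F8. Bu4NF (THF, rt) should expel diphenylmethane and leave (R)-(3,4-dimethoxyphenyl)[(2S,3S,4S)-4-[fluoro(dimethyl)silyl]-3-(4-methoxyphenyl)oxolan-2-yl]methanol F9, which H2O2 and KHCO3 (MeOH–THF, rt) would oxidise with retention to 14.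

Step 6. Hydride delivery through the non-chelated conformer may compete and erode the selectivity at C1', or C2 may epimerise before the ketone is reduced. The fallback replaces substrate control by reagent control and runs from 11 to 12. It is a Corey–Bakshi–Shibata reduction with (R)-2-methyl-CBS-oxazaborolidine (20 mol %) and BH3·SMe2 in THF at −20 °C. The catalyst antipode is chosen so that, with the aryl group as the large substituent, hydride is delivered to the Si face of the ketone. This fallback makes no new compound (F0).

**Further compounds**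

F1 | step 5 | (3,4-dimethoxyphenyl)[(2R,3R,4R)-4-[dimethyl(phenyl)silyl]-3-(4-methoxyphenyl)oxolan-2-yl]methanone | COc1ccc([C@@H]2[C@H](C(=O)c3ccc(OC)c(OC)c3)OC[C@@H]2[Si](C)(C)c2ccccc2)cc1
F0 | step 6 | none | none
F2 | step 7 | diphenylmethyllithium | [Li]C(c1ccccc1)c1ccccc1
F3 | step 7 | benzhydryl(chloromethyl)dimethylsilane | ClC[Si](C)(C)C(c1ccccc1)c1ccccc1
F4 | step 7 | benzhydryl(iodomethyl)dimethylsilane | IC[Si](C)(C)C(c1ccccc1)c1ccccc1
F5 | step 7 | benzhydryl[3-(4-methoxyphenyl)prop-2-yn-1-yl]dimethylsilane | COc1ccc(cc1)C#CC[Si](C)(C)C(c1ccccc1)c1ccccc1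
F6 | step 7 | (Z)-benzhydryl[3-(4-methoxyphenyl)prop-2-en-1-yl]dimethylsilane | COc1ccc(cc1)/C=C\C[Si](C)(C)C(c1ccccc1)c1ccccc1
F7 | step 7 | [(2S,3S,4S)-4-[benzhydryl(dimethyl)silyl]-3-(4-methoxyphenyl)oxolan-2-yl](3,4-dimethoxyphenyl)methanone | COc1ccc([C@H]2[C@@H](C(=O)c3ccc(OC)c(OC)c3)OC[C@H]2[Si](C)(C)C(c2ccccc2)c2ccccc2)cc1
F8 | step 7 | (R)-[(2S,3S,4S)-4-[benzhydryl(dimethyl)silyl]-3-(4-methoxyphenyl)oxolan-2-yl](3,4-dimethoxyphenyl)methanol | COc1ccc([C@H]2[C@@H]([C@H](O)c3ccc(OC)c(OC)c3)OC[C@H]2[Si](C)(C)C(c2ccccc2)c2ccccc2)cc1
F9 | step 7 | (R)-(3,4-dimethoxyphenyl)[(2S,3S,4S)-4-[fluoro(dimethyl)silyl]-3-(4-methoxyphenyl)oxolan-2-yl]methanol | COc1ccc([C@H]2[C@@H]([C@H](O)c3ccc(OC)c(OC)c3)OC[C@H]2[Si](C)(C)F)cc1
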